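**Retrosynthetic overview**
1. Last step: both 3-pyridyl rings are attached at once by double hydroboration/B-alkyl Suzuki coupling of a bis(terminal alkene) bicyclic core with two equivalents of 3-bromopyridine.
2. Key step (in place of the intramolecular nitrone–alkene cycloaddition): C3 is set by convex-face hydride delivery to a bicyclic N-alkoxy oxocarbenium ion, formed from a hemiketal (octenyllithium + cis-fused isoxazolidin-5-one).
3. Ring B (isoxazolidine) is closed as that lactone: the N–O bond is made on nitrogen (N-oxidation/Cope elimination of a cyanoethyl amine), then the N–OH is acylated by the cis ester.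
4. Ring A (cyclopentane) with C3a/C6a comes intact from a chiral-pool cis-β-amino ester; the N-chain is added by reductive amination with tridec-12-enal (from 11-bromoundec-1-ene + oxirane).
5. Ring order: ring A bought → ring B closed (step 5) → C3 set (step 7) → both pyridine rings appended (step 8).

Assumption: ethyl (1S,2R)-2-aminocyclopentane-1-carboxylate hydrochloride (ester of ent-cispentacin) is bought as the single enantiomer, and the target is exactly the given SMILES, i.e. (3S,3aS,6aR).

**Route**

Step 1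
Reactants: 1 11-bromoundec-1-ene
Product: 3 tridec-12-en-1-ol, via undec-10-en-1-ylmagnesium bromide 2 (not isolated)
Conditions: Mg turnings, THF, 40 °C; then oxirane, CuI (5 mol %), −30 to 0 °C; 1 M HCl work-up
Reagents that add atoms: oxirane (ethylene oxide), C1CO1
Why: Grignard formation and CuI-catalysed epoxide opening give a clean two-carbon homologation to the C13 alcohol without touching the terminal alkene; no stereocenter is involved.

Step 2
Reactants: 3 tridec-12-en-1-ol
Product: 4 tridec-12-enal
Conditions: TEMPO (2,2,6,6-tetramethylpiperidin-1-oxyl, 10 mol %), PhI(OAc)2 (1.1 equiv), CH2Cl2, rt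
Reagents that add atoms: none
Why: Oxoammonium (TEMPO) oxidation stops at the aldehyde and leaves the terminal alkene alone.

Step 3
Reactants: 5 ethyl (1S,2R)-2-aminocyclopentane-1-carboxylate hydrochloride
Product: 6 ethyl (1S,2R)-2-[(2-cyanoethyl)amino]cyclopentane-1-carboxylate
Conditions: acrylonitrile (1.2 equiv), NaHCO3 (1.1 equiv), EtOH, rt
Reagents that add atoms: acrylonitrile, C=CC#N
Why: Aza-Michael addition of the α-branched primary amine stops at mono-addition and installs the arm that is later expelled by Cope elimination; the two bought stereocenters (future C3a and C6a) are not touched under these non-epimerising conditions.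

Step 4
Reactants: 6 ethyl (1S,2R)-2-[(2-cyanoethyl)amino]cyclopentane-1-carboxylate; 4 tridec-12-enal
Product: 8 ethyl (1S,2R)-2-[(2-cyanoethyl)(tridec-12-en-1-yl)amino]cyclopentane-1-carboxylate, via iminium ion 7 (not isolated)
Conditions: NaBH(OAc)3 (1.5 equiv), AcOH (1 equiv), ClCH2CH2Cl, rt
Reagents that add atoms: none
Why: Reductive amination attaches the C13 chain chemoselectively in the presence of nitrile, ester and alkene; no stereocenter is formed or disturbed.

Step 5
Reactants: 8 ethyl (1S,2R)-2-[(2-cyanoethyl)(tridec-12-en-1-yl)amino]cyclopentane-1-carboxylate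
Product: 11 (3aS,6aR)-1-(tridec-12-en-1-yl)hexahydro-3H-cyclopenta[c]isoxazol-3-one, via amine N-oxide 9 (not isolated), via N-hydroxy amino ester 10 (not isolated)
Conditions: mCPBA (1.0 equiv), CH2Cl2, −78 °C to rt; then solvent switch to PhMe, 60 °C, argon
Reagents that add atoms: mCPBA (3-chloroperoxybenzoic acid), OOC(=O)c1cccc(Cl)c1
Why: Amine N-oxidation is far faster than alkene epoxidation, the Cope elimination goes only into the acidic C–H next to the nitrile (the C3a–H is anti to nitrogen and cannot take part, so nothing epimerises), and the new N–OH is acylated by the cis ester (lactonisation) to close ring B as the only possible cis-fused bicycle.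

Step 6
Reactants: 11 (3aS,6aR)-1-(tridec-12-en-1-yl)hexahydro-3H-cyclopenta[c]isoxazol-3-one; 12 8-bromooct-1-ene
Product: 14 (3aS,6aR)-3-(oct-7-en-1-yl)-1-(tridec-12-en-1-yl)hexahydro-1H-cyclopenta[c]isoxazol-3-ol (C3 epimers), via oct-7-en-1-yllithium 13 (not isolated)
Conditions: 12, Li metal (2.2 equiv), Et2O, −10 °C; add to 11 (1.1 equiv RLi), THF, −78 °C; AcOH quench at −78 °C, cold work-up, use crude
Reagents that add atoms: none
Why: Organolithium mono-addition to a lactone at −78 °C gives the lactol because the tetrahedral adduct survives until the quench (as it does when isoxazolidin-5-ones are reduced to lactols by hydride), and with no copper salt present a hard carbon nucleophile attacks C=O and not N of the O-acyl hydroxylamine; the C3 centre formed here is erased in step 7.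

Step 7
Reactants: 14 (3aS,6aR)-3-(oct-7-en-1-yl)-1-(tridec-12-en-1-yl)hexahydro-1H-cyclopenta[c]isoxazol-3-ol
Product: 16 (3S,3aS,6aR)-3-(oct-7-en-1-yl)-1-(tridec-12-en-1-yl)hexahydro-1H-cyclopenta[c]isoxazole, via oxocarbenium ion 15 (not isolated)
Conditions: Et3SiH (3 equiv), BF3·OEt2 (2.5 equiv, promoter), CH2Cl2, −78 to −30 °C
Reagents that add atoms: none
Why: Proposed new method: BF3 ionises the hemiketal to a cyclic N-alkoxy oxocarbenium ion (the cation that 5-acetoxyisoxazolidines give in Lewis-acid N,O-nucleoside couplings) and Et3SiH delivers hydride to C3 from the convex face of the cis-fused bicyclo[3.3.0] cation, anti to the cyclopentane ring, which puts H3 cis to H3a/H6a and the octenyl chain on the concave face, i.e. (3S), while any C3a epimerisation through the enol ether is harmless because only the cis ring fusion can re-form; the closest known reaction type is the silane/Lewis-acid reductive deoxygenation of lactols (lactone, alkyllithium, then Et3SiH/BF3·OEt2) used for C-glycosides and 2-alkyl tetrahydrofurans.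

Step 8
Reactants: 16 (3S,3aS,6aR)-3-(oct-7-en-1-yl)-1-(tridec-12-en-1-yl)hexahydro-1H-cyclopenta[c]isoxazole; 17 3-bromopyridine
Product: 19 pyrinodemin B = (3S,3aS,6aR)-1-[13-(pyridin-3-yl)tridecyl]-3-[8-(pyridin-3-yl)octyl]hexahydro-1H-cyclopenta[c]isoxazole, via bis(9-BBN) borane adduct 18 (not isolated)
Conditions: 9-BBN (2.5 equiv), THF, 0 °C to rt; then 17 (2.6 equiv in total), PdCl2(dppf) (dppf = 1,1'-bis(diphenylphosphino)ferrocene, 10 mol %), 3 M aq NaOH, THF, 65 °C
Reagents that add atoms: 3-bromopyridine (the second equivalent of 17, one pyridyl ring per alkene terminus), Brc1cccnc1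
Why: Anti-Markovnikov hydroboration of both terminal alkenes followed by a twofold B-alkyl Suzuki–Miyaura coupling consumes two equivalents of 3-bromopyridine (one per alkylborane terminus) and attaches both 3-pyridyl rings in one operation; the N–O bond of an N,N,O-trialkylhydroxylamine is inert to 9-BBN and to PdCl2(dppf), and no stereocenter is touched.

**Compound list**
1 | 11-bromoundec-1-ene | C=CCCCCCCCCCBr | starting material
2 | undec-10-en-1-ylmagnesium bromide | C=CCCCCCCCCC[Mg]Br | intermediate
3 | tridec-12-en-1-ol | C=CCCCCCCCCCCCO | intermediate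
4 | tridec-12-enal | C=CCCCCCCCCCCC=O | intermediate
5 | ethyl (1S,2R)-2-aminocyclopentane-1-carboxylate hydrochloride | CCOC(=O)[C@H]1CCC[C@H]1N.Cl | starting material
6 | ethyl (1S,2R)-2-[(2-cyanoethyl)amino]cyclopentane-1-carboxylate | CCOC(=O)[C@H]1CCC[C@H]1NCCC#N | intermediate
7 | N-(2-cyanoethyl)-N-[(1R,2S)-2-(ethoxycarbonyl)cyclopentyl]tridec-12-en-1-iminium ion | CCOC(=O)[C@H]1CCC[C@H]1[N+](CCC#N)=CCCCCCCCCCCC=C | intermediate
8 | ethyl (1S,2R)-2-[(2-cyanoethyl)(tridec-12-en-1-yl)amino]cyclopentane-1-carboxylate | CCOC(=O)[C@H]1CCC[C@H]1N(CCC#N)CCCCCCCCCCCC=C | intermediate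
9 | ethyl (1S,2R)-2-[(2-cyanoethyl)(tridec-12-en-1-yl)amino]cyclopentane-1-carboxylate N-oxide (N-epimer mixture) | CCOC(=O)[C@H]1CCC[C@H]1[N+]([O-])(CCC#N)CCCCCCCCCCCC=C | intermediate
10 | ethyl (1S,2R)-2-[hydroxy(tridec-12-en-1-yl)amino]cyclopentane-1-carboxylate | CCOC(=O)[C@H]1CCC[C@H]1N(O)CCCCCCCCCCCC=C | intermediate
11 | (3aS,6aR)-1-(tridec-12-en-1-yl)hexahydro-3H-cyclopenta[c]isoxazol-3-one (cis-fused isoxazolidin-5-one) | C=CCCCCCCCCCCCN1OC(=O)[C@H]2CCC[C@H]21 | intermediate
12 | 8-bromooct-1-ene | C=CCCCCCCBr | starting material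
13 | oct-7-en-1-yllithium | C=CCCCCCC[Li] | intermediate
14 | (3aS,6aR)-3-(oct-7-en-1-yl)-1-(tridec-12-en-1-yl)hexahydro-1H-cyclopenta[c]isoxazol-3-ol (C3 epimers) | C=CCCCCCCCCCCCN1OC(O)(CCCCCCC=C)[C@H]2CCC[C@H]21 | intermediate
15 | (3aS,6aR)-3-(oct-7-en-1-yl)-1-(tridec-12-en-1-yl)-1,3a,4,5,6,6a-hexahydrocyclopenta[c]isoxazol-2-ium (C3=O2 oxocarbenium ion) | C=CCCCCCCCCCCCN1[O+]=C(CCCCCCC=C)[C@H]2CCC[C@H]21 | intermediate
16 | (3S,3aS,6aR)-3-(oct-7-en-1-yl)-1-(tridec-12-en-1-yl)hexahydro-1H-cyclopenta[c]isoxazole | C=CCCCCCCCCCCCN1O[C@@H](CCCCCCC=C)[C@H]2CCC[C@H]21 | intermediate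
17 | 3-bromopyridine | Brc1cccnc1 | starting material
18 | (3S,3aS,6aR)-3-[8-(9-borabicyclo[3.3.1]nonan-9-yl)octyl]-1-[13-(9-borabicyclo[3.3.1]nonan-9-yl)tridecyl]hexahydro-1H-cyclopenta[c]isoxazole | C1CCC2CCCC1B2CCCCCCCCCCCCCN1O[C@@H](CCCCCCCCB2C3CCCC2CCC3)[C@H]2CCC[C@H]21 | intermediate
19 | pyrinodemin B, (3S,3aS,6aR)-1-[13-(pyridin-3-yl)tridecyl]-3-[8-(pyridin-3-yl)octyl]hexahydro-1H-cyclopenta[c]isoxazole | c1cncc(CCCCCCCCCCCCCN2O[C@@H](CCCCCCCCc3cccnc3)[C@H]3CCC[C@H]32)c1 | target

**Totals**
Total steps: 8. Longest linear sequence: 7 steps (1, 2, 4, 5, 6, 7, 8, from 11-bromoundec-1-ene); 6 steps from amino ester 5.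

**Three steps most likely to fail**

First, step 5 (over-oxidation of 10 to a nitrone, or slow ring closure on the ethyl ester). The fallback sets out from 5 and 4 and comes back at 11. Amino ester 5 is free-based (NaHCO3) and condensed with 4 (MgSO4, CH2Cl2) to the imine ethyl (1S,2R)-2-{[(E)-tridec-12-en-1-ylidene]amino}cyclopentane-1-carboxylate F1. NaBH4/EtOH reduces it to the secondary amine ethyl (1S,2R)-2-(tridec-12-en-1-ylamino)cyclopentane-1-carboxylate F2. Dibenzoyl peroxide/K2HPO4 (DMF, rt) oxygenates nitrogen directly to ethyl (1S,2R)-2-[(benzoyloxy)(tridec-12-en-1-yl)amino]cyclopentane-1-carboxylate F3. LiOH (THF/H2O, 0 °C) cleaves benzoate and ethyl ester to (1S,2R)-2-[hydroxy(tridec-12-en-1-yl)amino]cyclopentane-1-carboxylic acid F4, and EDC·HCl (CH2Cl2, 0 °C) dehydrates it to lactone 11.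

Second, step 6 (second addition after collapse of the tetrahedral adduct, or α-deprotonation of the lactone). The fallback sets out from 11 and comes back at 14. Lactone 11 is opened with MeNH(OMe)·HCl/AlMe3 (CH2Cl2, 0 °C) to the Weinreb amide (1S,2R)-2-[hydroxy(tridec-12-en-1-yl)amino]-N-methoxy-N-methylcyclopentane-1-carboxamide F5. Oct-7-en-1-yllithium 13 (2.2 equiv, the first equivalent deprotonating N–OH; THF, −78 °C) adds once to the chelated amide. On the mild acidic quench the keto hydroxylamine closes to hemiketal 14, so the ketone never sits in base.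

Third, step 7 (face selectivity of the hydride on cation 15; possible β-elimination of the hemiketal to an enone, which would erode C6a). The fallback sets out from 14 and comes back at 16. LiBH(s-Bu)3 (THF, −78 °C) reduces the ring-opened keto tautomer of 14 under Felkin–Anh control (C6a as the large group) to (1R)-1-{(1S,2R)-2-[hydroxy(tridec-12-en-1-yl)amino]cyclopentyl}non-8-en-1-ol F6. An intramolecular Mitsunobu etherification (PBu3, 1,1'-(azodicarbonyl)dipiperidine, THF, 0 °C) then closes the O–C3 bond by SN2 with inversion to give 16. C3 is thus set by substitution at a defined carbinol and not by the face of a cation.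

**Further compounds**
F1 | step 5 | ethyl (1S,2R)-2-{[(E)-tridec-12-en-1-ylidene]amino}cyclopentane-1-carboxylate | CCOC(=O)[C@H]1CCC[C@H]1/N=C/CCCCCCCCCCC=C
F2 | step 5 | ethyl (1S,2R)-2-(tridec-12-en-1-ylamino)cyclopentane-1-carboxylate | CCOC(=O)[C@H]1CCC[C@H]1NCCCCCCCCCCCC=C
F3 | step 5 | ethyl (1S,2R)-2-[(benzoyloxy)(tridec-12-en-1-yl)amino]cyclopentane-1-carboxylate | CCOC(=O)[C@H]1CCC[C@H]1N(OC(=O)c1ccccc1)CCCCCCCCCCCC=C
F4 | step 5 | (1S,2R)-2-[hydroxy(tridec-12-en-1-yl)amino]cyclopentane-1-carboxylic acid | OC(=O)[C@H]1CCC[C@H]1N(O)CCCCCCCCCCCC=C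
F5 | step 6 | (1S,2R)-2-[hydroxy(tridec-12-en-1-yl)amino]-N-methoxy-N-methylcyclopentane-1-carboxamide | CON(C)C(=O)[C@H]1CCC[C@H]1N(O)CCCCCCCCCCCC=C
F6 | step 7 | (1R)-1-{(1S,2R)-2-[hydroxy(tridec-12-en-1-yl)amino]cyclopentyl}non-8-en-1-ol | O[C@H](CCCCCCC=C)[C@H]1CCC[C@H]1N(O)CCCCCCCCCCCC=C
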